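Percent of the combined charge is the unit of every reading here, so two products can be divided directly.

- cedar: starting material 0.24 M; other conformer 0.18 M; run made earlier
- flask: starting material 0.24 M; other conformer 0.120 M; time 5.0 h

- cedar (time / min: isomer of the product A / %, target / %, starting material / %): 2.50: 0.3, 0.2, 54.9; 5.00: 2.5, 0.2, 54.4; 8.00: 2.1, 4.0, 53.4; 15.0: 4.0, 5.2, 49.7; 30.0: 7.7, 8.2, 40.2

(standard deviation of a reading: 1 percentage point)

- the analysis behind the earlier runs scatters by 1 percentage point, standard deviation
- reactions considered so far: target <-> isomer of the product B; other conformer -> isomer of the product A; other conformer <-> third conformer; starting material -> target; target -> over-reaction product; third conformer -> third product; starting material <-> other conformer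

* share of isomer of the product A in isomer of the product A plus target at 1.0 min
* share of isomer of the product A in isomer of the product A plus target at 15 min
* share of isomer of the product A in isomer of the product A plus target at 5.0 h
* which of isomer of the product A and target there is more of at 5.0 h

We take target to come from starting material and isomer of the product A from other conformer. Cedar's last readings, at 30.0 min, give 0.939 isomer of the product A per target. Dividing out cedar's charges gives the selectivity factor s = 1.25, a reading carrying the scatter of 1 percentage point: what a molecule of other conformer yields against a molecule of starting material. Multiplying s by the flask's charge of other conformer over starting material gives ρ = 0.626, our estimate of the rate of forming isomer of the product A over that of forming target at the first moment. The share asked for is then ρ/(1+ρ), or 38.5%, which we commit to at 1.0 min and 15 min.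

One number is not enough for 5.0 h. Cedar's starting material had lost 17 points by 30.0 min, and the target reading was half of that, so the rest did not stand as target. Target also has two exits among the listed steps and isomer of the product A has none, so we expect the flask's share to pass half, as a judgement rather than a figure from ρ.

The forecast gave 35%, 37% and 68% at those times, with isomer of the product A leading, noting “Target is probably eroded by side reactions”.

The flask gives 38.3% at 1.0 min against our 38.5%, then 38.8% at 15 min and 60.1% at 5.0 h, where isomer of the product A stands at 28.2% and target at 18.7%.

    target ⇌ isomer of the product B (K = 0.880, k = 7.70 × 10⁻⁵ s⁻¹)
    other conformer → isomer of the product A (k = 1.50 × 10⁻⁴ s⁻¹)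
    other conformer ⇌ third conformer (K = 0.380, k = 7.90 × 10⁻⁴ s⁻¹)
    starting material → target (k = 1.20 × 10⁻⁴ s⁻¹)
    target → over-reaction product (k = 1.60 × 10⁻⁵ s⁻¹)
    third conformer → third product (k = 5.40 × 10⁻⁴ s⁻¹)
    starting material ⇌ other conformer (K = 0.800, k = 3.70 × 10⁻⁴ s⁻¹)

The neighbour flask, charged with 0.060 M of starting material and the same other conformer, has ρ = 2.50, so its share at the first moment should be 71.5%. That neighbour flask shows 70.5% at 1.0 min, 62.9% at 15 min and 66.1% at 5.0 h.

The data stem from a simulated flask from invented constants.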